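**Retrosynthetic overview**
1. Ring C is numbered C1 (quaternary: CH3 and Ca, with Ca=Cb–C3A of coumarin A), C2, C3, C4 (CH3), C5 (=CH), C6 (H and C3B of coumarin B). The route rests on one feature: Ca and C3B stand cis on the neighbouring atoms C1 and C6, so a temporary Ca=C3B bond makes them two corners of a cyclobutene fused to ring C along C1–C6.
2. Late disconnections are Cb–C3A (Heck coupling of the C1 vinyl group with a 3-bromocoumarin) and C3B–C4B plus O1B–C2B (ester aldol with a protected salicylaldehyde, then lactonisation). They lead back to ring C with cis vinyl groups on C1 and C6.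
3. Both vinyl groups come from ethenolysis of the cyclobutene. Before that, while the clamp still holds C6, the C5 ketone is used to bring in the C4 methyl group and the C4=C5 alkene.
4. The cyclobutene comes from an enantioselective [2+2] photocycloaddition of acetylene across C1=C6 of 3-methylcyclohex-2-en-1-one (carbonyl = C5).
5. Ring order: ring C is bought; the cyclobutene is made in step 1 and opened in step 5; the pyranone ring of coumarin B is closed in step 11; coumarin A arrives complete in step 14.

Key step: step 1

Assumption: the oxazaborolidine built from the (S)-diarylprolinol is taken to leave open the enone face that gives the (1S,6R) photoadduct, by analogy with alkene additions to bound cyclic enones. If the sense is the opposite, the (R)-prolinol is used.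

**Step 1**
Reactants: 1 3-methylcyclohex-2-en-1-one; 2 acetylene
Product: 3 (1S,6R)-6-methylbicyclo[4.2.0]oct-7-en-2-one (cis-fused)
Conditions: 2 (acetone-free, saturated solution), oxazaborolidine from (S)-α,α-bis(3,5-dimethylphenyl)prolinol and 2,4,6-trifluorophenylboronic acid (50 mol %), AlBr3 (50 mol %), CH2Cl2, −75 °C, hν (366 nm); Et3N quench at −75 °C
Reagents that add atoms: none
Why: Proposed new method: binding of the AlBr3-activated oxazaborolidine to the C5 carbonyl moves the strong π–π* band of 1 to longer wavelength, so at 366 nm the bound enone takes nearly all the light, crosses to its triplet state and adds to 2 stepwise through a 1,4-diradical that closes after spin inversion. The closest known reaction types are the racemic enone–acetylene [2+2] photocycloaddition and the chiral-Lewis-acid [2+2] photocycloaddition of cyclic enones to simple alkenes such as ethylene, whose combination has not been shown. One ring is closed, the four-membered one, by radical addition followed by 1,4-diradical recombination, which forms C1–Ca and C6–C3B. C1 is set by the catalyst, whose aryl groups cover one face of the bound enone so that 2 arrives from the open face, and C6 follows from C1 because a cyclobutene can be fused to the six-membered ring only in the cis sense. The step needs enantioface selectivity, secured by the high loading, the low temperature and the long wavelength that hold down the reaction of free 1, while no regiochemical question arises because 2 is symmetric. It also needs 3 to stay unexcited, because a photochemical 1,3-acyl shift (C5 moving from C6 to Ca) would give the mirror image of 3, and the weak n–π* band of 3 lies well below 366 nm; the large excess of 2 keeps excited 1 away from the strained alkene of 3.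

**Step 2**
Reactants: 3 (1S,6R)-6-methylbicyclo[4.2.0]oct-7-en-2-one
Product: 7 (1S,6R)-6-methyl-3-methylidenebicyclo[4.2.0]oct-7-en-2-one, via lithium enolate 4 (not isolated), via Mannich base 5 (not isolated), via ammonium iodide 6 (not isolated)
Conditions: LiN(i-Pr)2, THF, −78 °C; [CH2=NMe2]I, −78 → 0 °C; crude amine, MeI, Et2O, 23 °C; NaHCO3 aq, CH2Cl2, 23 °C
Reagents that add atoms: Eschenmoser's salt C=[N+](C)C.[I-]; iodomethane CI (its methyl group stays only in 6)
Why: Kinetic deprotonation by the bulky amide should take a proton from the open C4 methylene rather than the C6 methine next to quaternary C1, the enolate undergoes a Mannich reaction with the iminium salt, and exhaustive methylation with mild E1cB (Hofmann-type) elimination gives the exocyclic enone, with no new stereocentre kept and C6 unable to invert because only the cis fusion is possible.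

**Step 3**
Reactants: 7 (1S,6R)-6-methyl-3-methylidenebicyclo[4.2.0]oct-7-en-2-one
Product: 9 (1S,6R)-3,6-dimethylbicyclo[4.2.0]octa-2,7-dien-2-yl trifluoromethanesulfonate, via lithium enolate 8 (not isolated)
Conditions: LiBH(s-Bu)3, THF, −78 °C; Comins' reagent, −78 → 0 °C
Reagents that add atoms: Comins' reagent FC(F)(F)S(=O)(=O)N(c1ccc(Cl)cn1)S(=O)(=O)C(F)(F)F
Why: Conjugate (1,4) hydride reduction of the s-cis enone by the bulky borohydride, for which the shielded C5 carbonyl is hard to reach, creates the C4 methyl group and gives the C4=C5 enolate as the only regioisomer without any acid–base equilibrium that could involve the allylic C6–H, and O-sulfonylation fixes it as the enol triflate.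

**Step 4**
Reactants: 9 (1S,6R)-3,6-dimethylbicyclo[4.2.0]octa-2,7-dien-2-yl trifluoromethanesulfonate
Product: 10 (1R,6R)-3,6-dimethylbicyclo[4.2.0]octa-2,7-diene
Conditions: Pd(OAc)2 (5 mol %), PPh3 (10 mol %), HCO2H, Et3N, DMF, 60 °C; pentane extraction, kept in solution (volatile)
Reagents that add atoms: none
Why: In this palladium-catalysed formate reduction of an enol triflate, oxidative addition to zerovalent palladium, exchange of triflate for formate, loss of CO2 and reductive elimination place H on C5 with the alkene held at C4=C5, and excess formate should intercept the hindered alkenylpalladium species before it can add to the cyclobutene.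

**Step 5**
Reactants: 10 (1R,6R)-3,6-dimethylbicyclo[4.2.0]octa-2,7-diene; 11 ethylene
Product: 12 (3R,4R)-3,4-diethenyl-1,4-dimethylcyclohex-1-ene (vinyl groups cis)
Conditions: 11 (1 atm, saturated), second-generation Grubbs catalyst RuCl2(=CHPh)(H2IMes)(PCy3) (3 mol %), 1,4-benzoquinone (10 mol %), CH2Cl2 (0.02 M), 23 °C
Reagents that add atoms: none
Why: Ring-opening metathesis with ethylene (ethenolysis) is driven by release of cyclobutene strain, leaves the trisubstituted C4=C5 alkene untouched, and turns Ca and C3B into two vinyl groups whose cis relation is inherited from the ring fusion because no bond to C1 or C6 is broken.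

**Step 6**
Reactants: 12 (3R,4R)-3,4-diethenyl-1,4-dimethylcyclohex-1-ene
Product: 14 2-[(1R,6R)-6-ethenyl-3,6-dimethylcyclohex-2-en-1-yl]ethan-1-ol, via trialkylborane 13 (not isolated)
Conditions: Sia2BH (from BH3·THF and 2-methylbut-2-ene, 1.05 equiv), THF, −20 → 0 °C; NaOH aq, H2O2, 0 °C
Reagents that add atoms: hydrogen peroxide OO; disiamylborane CC(C)C(C)BC(C)C(C)C (boron and siamyl groups stay only in 13)
Why: Hydroboration–oxidation with a bulky dialkylborane is governed by steric access, so boron should reach the terminal carbon of the C6 vinyl group (on a tertiary carbon) faster than that of the C1 vinyl group (neopentyl-type, on the quaternary carbon) and should not touch the ring alkene, and oxidation gives the primary alcohol.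

**Step 7**
Reactants: 14 2-[(1R,6R)-6-ethenyl-3,6-dimethylcyclohex-2-en-1-yl]ethan-1-ol
Product: 15 [(1R,6R)-6-ethenyl-3,6-dimethylcyclohex-2-en-1-yl]acetic acid
Conditions: TEMPO (20 mol %), PhI(OAc)2 (2.4 equiv), MeCN–H2O (1:1), 23 °C
Reagents that add atoms: water O
Why: Oxoammonium-mediated oxidation in the presence of water takes the primary alcohol through the aldehyde hydrate to the acid, whose carbonyl carbon becomes C2B, and this reaction type is known to spare isolated alkenes.

**Step 8**
Reactants: 15 [(1R,6R)-6-ethenyl-3,6-dimethylcyclohex-2-en-1-yl]acetic acid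
Product: 16 methyl [(1R,6R)-6-ethenyl-3,6-dimethylcyclohex-2-en-1-yl]acetate
Conditions: MeI, K2CO3, DMF, 23 °C
Reagents that add atoms: iodomethane CI
Why: SN2 O-alkylation of the carboxylate gives the methyl ester needed for clean enolate formation.

**Step 9**
Reactants: 17 2,4-dihydroxy-3-methoxybenzaldehyde
Product: 18 3-methoxy-2,4-bis(methoxymethoxy)benzaldehyde
Conditions: NaH (2.4 equiv), MOMCl (2.5 equiv), DMF, 0 → 23 °C
Reagents that add atoms: chloromethyl methyl ether COCCl
Why: Williamson-type O-alkylation of both phenoxides forms the two acetals, the strong base overcoming the hydrogen bond between the 2-OH and the aldehyde.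

**Step 10**
Reactants: 16 methyl [(1R,6R)-6-ethenyl-3,6-dimethylcyclohex-2-en-1-yl]acetate; 18 3-methoxy-2,4-bis(methoxymethoxy)benzaldehyde
Product: 20 methyl 2-[(1S,6R)-6-ethenyl-3,6-dimethylcyclohex-2-en-1-yl]-3-hydroxy-3-[3-methoxy-2,4-bis(methoxymethoxy)phenyl]propanoate (mixture at the two new centres; ring C unchanged in space with the descriptor altered by ranking only), via lithium ester enolate 19 (not isolated)
Conditions: LiN(i-Pr)2, THF, −78 °C; 18, −78 °C; AcOH quench
Reagents that add atoms: none
Why: Aldol addition of the lithium ester enolate to the non-enolisable aldehyde forms the C3B–C4B bond, and both new stereocentres are erased in the next step so that their mixture does not matter.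

**Step 11**
Reactants: 20 the aldol adduct
Product: 22 3-[(1R,6R)-6-ethenyl-3,6-dimethylcyclohex-2-en-1-yl]-7-hydroxy-8-methoxy-2H-chromen-2-one, via Z-cinnamate 21 (not isolated)
Conditions: conc. HCl in MeOH (about 1 M), 45 °C
Reagents that add atoms: none
Why: Acid removes both acetals and ionises the electron-rich benzylic alcohol, E1 loss of the C3B proton places the aryl group trans to the bulky ring C residue and therefore cis to the ester (any other geometry can equilibrate through the stabilised benzylic cation), and the free 2-OH then lactonises to the coumarin, which is the thermodynamic sink.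

**Step 12**
Reactants: 23 7-hydroxy-8-methoxy-2H-chromen-2-one
Product: 24 8-methoxy-7-(methoxymethoxy)-2H-chromen-2-one
Conditions: MOMCl, i-Pr2NEt, CH2Cl2, 0 → 23 °C
Reagents that add atoms: chloromethyl methyl ether COCCl
Why: O-alkylation of the acidic 7-OH masks the phenol, which would otherwise direct bromination into the benzene ring and slow the oxidative addition in the coupling.

**Step 13**
Reactants: 24 8-methoxy-7-(methoxymethoxy)-2H-chromen-2-one
Product: 25 3-bromo-8-methoxy-7-(methoxymethoxy)-2H-chromen-2-one
Conditions: NBS, MeCN, 23 → 50 °C, dark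
Reagents that add atoms: N-bromosuccinimide O=C1CCC(=O)N1Br
Why: Electrophilic bromination goes to C3, the vinylogous para position of the 7-alkoxy donor and the usual site of attack in 7-alkoxycoumarins, and NBS leaves only succinimide so the acetal is not exposed to HBr.

**Step 14**
Reactants: 22 the coumarin B–ring C vinyl compound; 25 3-bromo-8-methoxy-7-(methoxymethoxy)-2H-chromen-2-one
Product: 26 3-[(E)-2-[(1R,2R)-2-(7-hydroxy-8-methoxy-2-oxo-2H-chromen-3-yl)-1,4-dimethylcyclohex-3-en-1-yl]ethenyl]-8-methoxy-7-(methoxymethoxy)-2H-chromen-2-one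
Conditions: Pd(OAc)2 (10 mol %), P(o-tol)3 (20 mol %), Et3N, DMF, 85 °C
Reagents that add atoms: none
Why: In this Mizoroki–Heck reaction the electron-poor alkenyl bromide adds to zerovalent palladium, the monosubstituted C1 vinyl group inserts with C3A going to the terminal carbon Cb, and syn β-hydride elimination can use only a hydrogen on Cb because C1 is quaternary, so the E-alkene should form without migration, as with 2-methylbut-3-en-2-ol, while the trisubstituted alkenes do not compete.

**Step 15**
Reactants: 26 the mono-MOM ether of the target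
Product: 27 3-[(E)-2-[(1R,2R)-2-(7-hydroxy-8-methoxy-2-oxo-2H-chromen-3-yl)-1,4-dimethylcyclohex-3-en-1-yl]ethenyl]-7-hydroxy-8-methoxy-2H-chromen-2-one (CNP0264408.1)
Conditions: HCl (about 1 M) in MeOH–THF, 40 °C
Reagents that add atoms: none
Why: Acid-catalysed acetal cleavage is easy here because the coumarin phenol is a good leaving group, so conditions mild enough to spare the trisubstituted alkene, the diene and both lactones should suffice, and no stereocentre is touched.

**Compound list**
1 | 3-methylcyclohex-2-en-1-one | CC1=CC(=O)CCC1 | starting material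
2 | acetylene | C#C | starting material
3 | (1S,6R)-6-methylbicyclo[4.2.0]oct-7-en-2-one | C[C@]12CCCC(=O)[C@H]1C=C2 | intermediate
4 | lithium C4=C5 enolate of 3 (not isolated) | C[C@]12CCC=C([O-])[C@H]1C=C2.[Li+] | intermediate
5 | 3-[(dimethylamino)methyl] derivative of 3, C3 epimers (not isolated) | C[C@]12CCC(CN(C)C)C(=O)[C@H]1C=C2 | intermediate
6 | trimethylammonium iodide of 5 (not isolated) | C[C@]12CCC(C[N+](C)(C)C)C(=O)[C@H]1C=C2.[I-] | intermediate
7 | (1S,6R)-6-methyl-3-methylidenebicyclo[4.2.0]oct-7-en-2-one | C[C@]12CCC(=C)C(=O)[C@H]1C=C2 | intermediate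
8 | lithium enolate from 1,4-reduction of 7 (not isolated) | C[C@]12CCC(C)=C([O-])[C@H]1C=C2.[Li+] | intermediate
9 | (1S,6R)-3,6-dimethylbicyclo[4.2.0]octa-2,7-dien-2-yl trifluoromethanesulfonate | C[C@]12CCC(C)=C(OS(=O)(=O)C(F)(F)F)[C@H]1C=C2 | intermediate
10 | (1R,6R)-3,6-dimethylbicyclo[4.2.0]octa-2,7-diene | C[C@]12CCC(C)=C[C@H]1C=C2 | intermediate
11 | ethylene | C=C | starting material
12 | (3R,4R)-3,4-diethenyl-1,4-dimethylcyclohex-1-ene | C=C[C@@]1(C)CCC(C)=C[C@H]1C=C | intermediate
13 | bis(3-methylbutan-2-yl)borane adduct at the C6 vinyl group (not isolated) | C=C[C@@]1(C)CCC(C)=C[C@H]1CCB(C(C)C(C)C)C(C)C(C)C | intermediate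
14 | 2-[(1R,6R)-6-ethenyl-3,6-dimethylcyclohex-2-en-1-yl]ethan-1-ol | C=C[C@@]1(C)CCC(C)=C[C@H]1CCO | intermediate
15 | [(1R,6R)-6-ethenyl-3,6-dimethylcyclohex-2-en-1-yl]acetic acid | C=C[C@@]1(C)CCC(C)=C[C@H]1CC(=O)O | intermediate
16 | methyl [(1R,6R)-6-ethenyl-3,6-dimethylcyclohex-2-en-1-yl]acetate | C=C[C@@]1(C)CCC(C)=C[C@H]1CC(=O)OC | intermediate
17 | 2,4-dihydroxy-3-methoxybenzaldehyde | O=Cc1ccc(O)c(OC)c1O | starting material
18 | 3-methoxy-2,4-bis(methoxymethoxy)benzaldehyde | O=Cc1ccc(OCOC)c(OC)c1OCOC | intermediate
19 | lithium enolate of 16 (not isolated) | C=C[C@@]1(C)CCC(C)=C[C@H]1C=C([O-])OC.[Li+] | intermediate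
20 | aldol adduct of 16 and 18 | C=C[C@@]1(C)CCC(C)=C[C@H]1C(C(=O)OC)C(O)c1ccc(OCOC)c(OC)c1OCOC | intermediate
21 | methyl (Z)-3-(2,4-dihydroxy-3-methoxyphenyl)-2-[(1R,6R)-6-ethenyl-3,6-dimethylcyclohex-2-en-1-yl]prop-2-enoate (not isolated) | C=C[C@@]1(C)CCC(C)=C[C@H]1/C(C(=O)OC)=C/c1ccc(O)c(OC)c1O | intermediate
22 | 3-[(1R,6R)-6-ethenyl-3,6-dimethylcyclohex-2-en-1-yl]-7-hydroxy-8-methoxy-2H-chromen-2-one | C=C[C@@]1(C)CCC(C)=C[C@H]1c1cc2ccc(O)c(OC)c2oc1=O | intermediate
23 | 7-hydroxy-8-methoxy-2H-chromen-2-one | COc1c(O)ccc2ccc(=O)oc12 | starting material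
24 | 8-methoxy-7-(methoxymethoxy)-2H-chromen-2-one | COCOc1ccc2ccc(=O)oc2c1OC | intermediate
25 | 3-bromo-8-methoxy-7-(methoxymethoxy)-2H-chromen-2-one | COCOc1ccc2cc(Br)c(=O)oc2c1OC | intermediate
26 | mono-MOM ether (coumarin A) of the target | COCOc1ccc2cc(/C=C/[C@@]3(C)CCC(C)=C[C@H]3c3cc4ccc(O)c(OC)c4oc3=O)c(=O)oc2c1OC | intermediate
27 | CNP0264408.1 | COc1c(O)ccc2cc(/C=C/[C@@]3(C)CCC(C)=C[C@H]3c3cc4ccc(O)c(OC)c4oc3=O)c(=O)oc12 | target

**Step count:** 15 steps in total. The longest linear sequence is 12 steps (1–8, 10, 11, 14, 15).

**Steps most likely to fail**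

Step 1.
- What may go wrong:
  - Capture of the bound triplet enone by acetylene may be slow. Light absorption by free enone (racemic background), addition of excited enone to the strained alkene of the product and the enantiomerising acyl shift would then gain weight.
  - The strong Lewis acid may consume acetylene.
  - It may also trigger an acid-induced skeletal rearrangement of the β,γ-unsaturated ketone (Cargill type) before the quench.
- Fallback (known chemistry, from 1 and 2, back at 3):
  - 1 and 2 are irradiated without Lewis acid (medium-pressure Hg lamp, Pyrex, CH2Cl2, −70 °C). This is the established racemic enone–acetylene photocycloaddition and gives racemic cis-6-methylbicyclo[4.2.0]oct-7-en-2-one F1; the acyl shift does no harm in the racemic series.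
  - Noyori ketalisation with (1R,2R)-1,2-diphenyl-1,2-bis(trimethylsilyloxy)ethane (cat. TMSOTf, CH2Cl2, −78 °C) gives two diastereomers, the hydrobenzoin ketal of the (1S,6R) ketone F2 and the hydrobenzoin ketal of the (1R,6S) ketone F3.
  - The ketal carbon is no stereocentre because the diol is C2-symmetric, so only two compounds have to be separated by chromatography or crystallisation.
  - Mild hydrolysis of F2 (1 M HCl, THF, 23 °C) returns 3.

Step 6.
- What may go wrong: the borane may discriminate too little between the two monosubstituted vinyl groups, and double hydroboration may occur, because the C6 vinyl group is itself crowded by the neighbouring quaternary carbon.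
- Fallback (from 12, back at 15):
  - The site is chosen by metathesis instead of by borane size. Cross metathesis of 12 with 4,4,5,5-tetramethyl-2-vinyl-1,3,2-dioxaborolane (second-generation Hoveyda–Grubbs catalyst RuCl2(=CH-C6H4-2-O-i-Pr)(H2IMes), CH2Cl2, 40 °C) should engage only the C6 vinyl group, since a vinyl group on a quaternary carbon is almost inert in cross metathesis. It gives the pinacol (E)-alkenylboronate F4.
  - NaBO3·4H2O (THF–H2O) oxidises the C–B bond to the enol and thus gives [(1R,6R)-6-ethenyl-3,6-dimethylcyclohex-2-en-1-yl]acetaldehyde F5.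
  - Pinnick oxidation (NaClO2, NaH2PO4, 2-methylbut-2-ene, t-BuOH–H2O) leads to 15.

Step 14.
- What may go wrong: migratory insertion of the neopentyl-type vinyl group, shielded by the cis coumarin B, may be slow, so that reduction or homocoupling of the bromide and decay of the catalyst take over.
- Fallback (from 22, back at 27): coumarin A is built on the vinyl group instead of being coupled to it.
  - Aldehyde-selective Tsuji–Wacker oxidation of 22 (PdCl2(PhCN)2, CuCl2, AgNO2, t-BuOH–MeNO2, O2, 23 °C), a reaction known to favour the aldehyde for vinyl groups on quaternary carbon, gives the C1-acetaldehyde F6.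
  - Knoevenagel–Doebner condensation with malonic acid under Linstead conditions (Et3N, 90 °C) gives the (E)-β,γ-unsaturated acid F7, which has Ca=Cb in place, its CH2 as C3A and its CO2H as C2A.
  - Perkin–Oglialoro condensation of F7 with 17 (Ac2O, Et3N, 110 °C) closes coumarin A and acetylates both phenols to give the target diacetate F8.
  - K2CO3 in MeOH at 0 °C followed by dilute acid gives 27.

**Further compounds**
F1 | step 1 | racemic cis-6-methylbicyclo[4.2.0]oct-7-en-2-one | C[C@]12CCCC(=O)[C@H]1C=C2.C[C@@]12CCCC(=O)[C@@H]1C=C2
F2 | step 1 | (R,R)-hydrobenzoin ketal of the (1S,6R) ketone | C[C@]12CCCC3(O[C@H](c4ccccc4)[C@@H](c4ccccc4)O3)[C@H]1C=C2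
F3 | step 1 | (R,R)-hydrobenzoin ketal of the (1R,6S) ketone | C[C@@]12CCCC3(O[C@H](c4ccccc4)[C@@H](c4ccccc4)O3)[C@@H]1C=C2
F4 | step 6 | pinacol (E)-2-[(1R,6R)-6-ethenyl-3,6-dimethylcyclohex-2-en-1-yl]ethenylboronate | C=C[C@@]1(C)CCC(C)=C[C@H]1/C=C/B1OC(C)(C)C(C)(C)O1
F5 | step 6 | [(1R,6R)-6-ethenyl-3,6-dimethylcyclohex-2-en-1-yl]acetaldehyde | C=C[C@@]1(C)CCC(C)=C[C@H]1CC=O
F6 | step 14 | [(1R,2R)-2-(7-hydroxy-8-methoxy-2-oxo-2H-chromen-3-yl)-1,4-dimethylcyclohex-3-en-1-yl]acetaldehyde | O=CC[C@@]1(C)CCC(C)=C[C@H]1c1cc2ccc(O)c(OC)c2oc1=O
F7 | step 14 | (E)-4-[(1R,2R)-2-(7-hydroxy-8-methoxy-2-oxo-2H-chromen-3-yl)-1,4-dimethylcyclohex-3-en-1-yl]but-3-enoic acid | OC(=O)C/C=C/[C@@]1(C)CCC(C)=C[C@H]1c1cc2ccc(O)c(OC)c2oc1=O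
F8 | step 14 | 7,7'-di-O-acetate of the target | COc1c(OC(C)=O)ccc2cc(/C=C/[C@@]3(C)CCC(C)=C[C@H]3c3cc4ccc(OC(C)=O)c(OC)c4oc3=O)c(=O)oc12
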